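Ring A is an isotetronic acid: its quaternary C5 (CO2Me, benzyl) is the ketone carbon of one arylpyruvate, and C4 (aryl), C3 (enol) and C2 (lactone C=O) are the benzylic, keto and ester carbons of a second. The retrosynthesis therefore cuts C4–C5 and O1–C2 of ring A first, as an aldol–lactonisation onto an α-keto ester that already carries the linker and ring B.
The next cut is the tertiary ether C–O bond between the C3 oxygen of ring B and the CMe2 carbon of the linker (enol O–H opening of a 2,2-dimethyloxirane), then C4–C5 and O1–C2 of ring B by the same aldol–lactonisation.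
Forward: three arylpyruvate units are drawn from aryl lactates, each keto ester being released by a neutral Dess–Martin oxidation just before use. Ring B is closed first and joined through its enol oxygen to the epoxide of a prenylated aryl lactate; the lactate is then unveiled to the α-keto ester, ring A is closed, and all silyl ethers are removed.
Stereochemistry: both quaternary C5 centres (R) come from one antipode of a bis(oxazoline)–Cu(OTf)2 catalyst. The linker carbinol (S) comes from a Shi epoxidation and survives ether formation because the epoxide is opened at its other, tertiary carbon.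

Key step: step 17

Notation: TBS = tert-butyldimethylsilyl, TES = triethylsilyl, TMS = trimethylsilyl, prenyl = 3-methylbut-2-en-1-yl. Butenolides are numbered O1, C2 (C=O), C3, C4 (aryl), C5 (quaternary). "RB-oxy" is the ring B unit bound through the oxygen on its C3: [(5R)-5-(methoxycarbonyl)-2-oxo-5-{[4-(TBS-oxy)-3-prenylphenyl]methyl}-4-[4-(TBS-oxy)phenyl]-2,5-dihydrofuran-3-yl]oxy.

Assumptions:
- The sense of induction of the Cu(OTf)2–bis(oxazoline) catalyst is taken from the square-planar chelate model for pyruvate esters, in which the (S,S) ligand leads to S tertiary alcohols; the (R,R) ligand is therefore used for both R centres.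
- The L-fructose-derived Shi ketone is taken to attack the face of the prenyl group opposite to that chosen by the D-fructose-derived ketone, giving the S epoxide.
- Compound 1 is used as the racemate because its carbinol centre is oxidised away; 12, 13, 21 and 22 form as epimer mixtures at the aryl-bearing carbon, which becomes sp2.

Step 1
Reactants: 1 (±)-2-hydroxy-3-(4-hydroxyphenyl)propanoic acid
Product: 2 methyl (±)-2-hydroxy-3-(4-hydroxyphenyl)propanoate
Conditions: MeOH, H2SO4 (cat.), reflux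
Reagents that add atoms: methanol, CO
Why: Fischer esterification of the acid in methanol leaves the phenol and the secondary alcohol untouched.

Step 2
Reactants: 2 methyl (±)-2-hydroxy-3-(4-hydroxyphenyl)propanoate
Product: 3 methyl (±)-3-[4-(TBS-oxy)phenyl]-2-hydroxypropanoate
Conditions: TBSCl (1.05 equiv), imidazole, DMF, 0 °C
Reagents that add atoms: tert-butyldimethylsilyl chloride, CC(C)(C)[Si](C)(C)Cl
Why: Silyl ether formation with one equivalent of chloride should select the more acidic phenol over the deactivated α-hydroxy ester, which must stay free for oxidation.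

Step 3
Reactants: 3 methyl (±)-3-[4-(TBS-oxy)phenyl]-2-hydroxypropanoate
Product: 4 methyl 3-[4-(TBS-oxy)phenyl]-2-oxopropanoate
Conditions: Dess–Martin periodinane, NaHCO3, CH2Cl2, 0 °C → rt
Reagents that add atoms: none
Why: Dess–Martin oxidation of an α-hydroxy ester to the α-keto ester runs under buffered neutral conditions that an aryl silyl ether tolerates.

Step 4
Reactants: 4 methyl 3-[4-(TBS-oxy)phenyl]-2-oxopropanoate
Product: 5 methyl (Z)-3-[4-(TBS-oxy)phenyl]-2-(TMS-oxy)acrylate
Conditions: TMSCl, Et3N, THF, 0 °C → rt; filtration under argon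
Reagents that add atoms: trimethylsilyl chloride, C[Si](C)(C)Cl
Why: O-silylation of the arylpyruvate through its hydrogen-bonded enol (enol silane formation) should give the Z isomer, in which aryl and ester are trans.

Step 5
Reactants: 6 3-iodo-L-tyrosine
Product: 7 (S)-2-hydroxy-3-(4-hydroxy-3-iodophenyl)propanoic acid
Conditions: NaNO2, 1 M H2SO4, H2O, 0 °C → rt
Reagents that add atoms: water, O
Why: Diazotisation of the α-amino acid and hydrolysis pass through the α-lactone (double inversion), so the hydroxy acid keeps the S configuration, which is in any case removed later by oxidation.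

Step 6
Reactants: 7 (S)-2-hydroxy-3-(4-hydroxy-3-iodophenyl)propanoic acid
Product: 8 methyl (S)-2-hydroxy-3-(4-hydroxy-3-iodophenyl)propanoate
Conditions: MeOH, H2SO4 (cat.), reflux
Reagents that add atoms: methanol, CO
Why: Fischer esterification, as in step 1, with the aryl iodide inert.

Step 7
Reactants: 8 methyl (S)-2-hydroxy-3-(4-hydroxy-3-iodophenyl)propanoate
Product: 9 methyl (S)-3-[4-(TBS-oxy)-3-iodophenyl]-2-hydroxypropanoate
Conditions: TBSCl (1.05 equiv), imidazole, DMF, 0 °C
Reagents that add atoms: tert-butyldimethylsilyl chloride, CC(C)(C)[Si](C)(C)Cl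
Why: Silyl ether formation selective for the phenol, whose acidity is raised by the ortho iodine, over the α-hydroxy ester.

Step 8
Reactants: 9 methyl (S)-3-[4-(TBS-oxy)-3-iodophenyl]-2-hydroxypropanoate
Product: 10 methyl (S)-3-[4-(TBS-oxy)-3-prenylphenyl]-2-hydroxypropanoate
Conditions: tributyl(3-methylbut-2-en-1-yl)stannane, Pd(PPh3)4 (5 mol %), DMF, 90 °C
Reagents that add atoms: tributyl(3-methylbut-2-en-1-yl)stannane, CCCC[Sn](CCCC)(CCCC)CC=C(C)C
Why: Stille coupling (oxidative addition of the aryl iodide to zerovalent palladium, transmetalation from tin, reductive elimination at the unsubstituted allyl terminus) should give the linear prenyl arene without touching the hydroxy ester or the silyl ether.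

Step 9
Reactants: 10 methyl (S)-3-[4-(TBS-oxy)-3-prenylphenyl]-2-hydroxypropanoate
Product: 11 methyl 3-[4-(TBS-oxy)-3-prenylphenyl]-2-oxopropanoate
Conditions: Dess–Martin periodinane, NaHCO3, CH2Cl2, 0 °C → rt; used at once
Reagents that add atoms: none
Why: Dess–Martin oxidation delivers the arylpyruvate as its keto tautomer under neutral conditions and spares the prenyl alkene.

Step 10
Reactants: 11 methyl 3-[4-(TBS-oxy)-3-prenylphenyl]-2-oxopropanoate; 5 methyl (Z)-3-[4-(TBS-oxy)phenyl]-2-(TMS-oxy)acrylate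
Product: 14 methyl (2R)-4-hydroxy-5-oxo-2-{[4-(TBS-oxy)-3-prenylphenyl]methyl}-3-[4-(TBS-oxy)phenyl]-2,5-dihydrofuran-2-carboxylate (ring B butenolide with free C3 enol), via silyl aldol adduct 12 (not isolated), via hydroxy keto diester 13 (not isolated)
Conditions: Cu(OTf)2 (20 mol %), 2,2'-isopropylidenebis[(4R)-4-tert-butyl-2-oxazoline] (22 mol %), 5 (2 equiv), THF, −78 → −20 °C; then 1 M HCl, THF, 0 °C → rt
Reagents that add atoms: none
Why: Mukaiyama aldol addition of the enol silane to the copper-chelated keto ester on its re face (ligand control) should set C5 of ring B as R, after which acid removes the silyl group, the tertiary alcohol lactonises onto the pyruvate ester of the former nucleophile (5-exo-trig) and the keto lactone enolises, erasing C4.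

Step 11
Reactants: 10 methyl (S)-3-[4-(TBS-oxy)-3-prenylphenyl]-2-hydroxypropanoate
Product: 15 methyl (S)-3-[4-(TBS-oxy)-3-prenylphenyl]-2-(TES-oxy)propanoate
Conditions: TESCl, imidazole, DMF, 0 °C → rt
Reagents that add atoms: triethylsilyl chloride, CC[Si](Cl)(CC)CC
Why: Silylation of the α-hydroxy ester masks the future keto ester with a group that can later be removed while the linker carbinol stays protected.

Step 12
Reactants: 15 methyl (S)-3-[4-(TBS-oxy)-3-prenylphenyl]-2-(TES-oxy)propanoate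
Product: 16 methyl (S)-3-[4-(TBS-oxy)-3-{[(2S)-3,3-dimethyloxiran-2-yl]methyl}phenyl]-2-(TES-oxy)propanoate
Conditions: 1,2:4,5-di-O-isopropylidene-β-L-erythro-2,3-hexodiulo-2,6-pyranose (0.3 equiv), KHSO5 (as Oxone, 2KHSO5·KHSO4·K2SO4), K2CO3, Bu4NHSO4, MeCN–CH2(OMe)2, aq. Na2B4O7 buffer, 0 °C
Reagents that add atoms: potassium peroxymonosulfate, [K+].[O-]S(=O)(=O)OO
Why: Shi epoxidation of the trisubstituted alkene by the chiral dioxirane (spiro transition state) should set the epoxide CH as S with the L-fructose-derived ketone, the only alkene present being the prenyl group.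

Step 13
Reactants: 14 ring B butenolide with free C3 enol; 16 methyl (S)-3-[4-(TBS-oxy)-3-{[(2S)-3,3-dimethyloxiran-2-yl]methyl}phenyl]-2-(TES-oxy)propanoate
Product: 17 methyl (2S)-3-{4-(TBS-oxy)-3-[(2S)-2-hydroxy-3-methyl-3-(RB-oxy)butyl]phenyl}-2-(TES-oxy)propanoate
Conditions: BF3·OEt2 (0.2 equiv), 16 (2 equiv, slow addition), 4 Å MS, CH2Cl2, −78 → −40 °C; Et3N quench
Reagents that add atoms: none
Why: Lewis acid-catalysed epoxide opening by the acidic enol O–H of 14 should occur at the tertiary carbon, which carries most of the positive charge (borderline SN1, as in acid-catalysed alcoholysis of 2,2-dimethyloxiranes), so the C–O bond at the secondary carbon is untouched and the S centre of 16 becomes the S carbinol; O-alkylation is the only outlet because C4 of the enol is fully substituted.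

Step 14
Reactants: 17 methyl (2S)-3-{4-(TBS-oxy)-3-[(2S)-2-hydroxy-3-methyl-3-(RB-oxy)butyl]phenyl}-2-(TES-oxy)propanoate
Product: 18 methyl (2S)-3-{4-(TBS-oxy)-3-[(2S)-2-(TBS-oxy)-3-methyl-3-(RB-oxy)butyl]phenyl}-2-(TES-oxy)propanoate
Conditions: TBSOTf, 2,6-lutidine, CH2Cl2, −78 → 0 °C
Reagents that add atoms: tert-butyldimethylsilyl triflate, CC(C)(C)[Si](C)(C)OS(=O)(=O)C(F)(F)F
Why: Silylation with the silyl triflate reaches the hindered secondary alcohol next to the quaternary carbon and protects it from the coming oxidation.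

Step 15
Reactants: 18 methyl (2S)-3-{4-(TBS-oxy)-3-[(2S)-2-(TBS-oxy)-3-methyl-3-(RB-oxy)butyl]phenyl}-2-(TES-oxy)propanoate
Product: 19 methyl (2S)-2-hydroxy-3-{4-(TBS-oxy)-3-[(2S)-2-(TBS-oxy)-3-methyl-3-(RB-oxy)butyl]phenyl}propanoate
Conditions: PPTS (cat.), MeOH–CH2Cl2, 0 °C → rt
Reagents that add atoms: none
Why: Mild acid-catalysed methanolysis cleaves the triethylsilyl ether selectively, the aryl and hindered secondary TBS ethers being far slower to react.

Step 16
Reactants: 19 methyl (2S)-2-hydroxy-3-{4-(TBS-oxy)-3-[(2S)-2-(TBS-oxy)-3-methyl-3-(RB-oxy)butyl]phenyl}propanoate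
Product: 20 methyl 2-oxo-3-{4-(TBS-oxy)-3-[(2S)-2-(TBS-oxy)-3-methyl-3-(RB-oxy)butyl]phenyl}propanoate
Conditions: Dess–Martin periodinane, NaHCO3, CH2Cl2, 0 °C → rt; used at once
Reagents that add atoms: none
Why: Dess–Martin oxidation of the only free hydroxyl gives the α-keto ester as the keto tautomer under neutral conditions that spare the enol ether, the prenyl group and the silyl ethers.

Step 17
Reactants: 20 methyl 2-oxo-3-{4-(TBS-oxy)-3-[(2S)-2-(TBS-oxy)-3-methyl-3-(RB-oxy)butyl]phenyl}propanoate; 5 methyl (Z)-3-[4-(TBS-oxy)phenyl]-2-(TMS-oxy)acrylate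
Product: 23 methyl (2R)-4-hydroxy-5-oxo-3-[4-(TBS-oxy)phenyl]-2-({4-(TBS-oxy)-3-[(2S)-2-(TBS-oxy)-3-methyl-3-(RB-oxy)butyl]phenyl}methyl)-2,5-dihydrofuran-2-carboxylate (pentasilylated target with free ring A enol), via silyl aldol adduct 21 (not isolated), via hydroxy keto diester 22 (not isolated)
Conditions: Cu(OTf)2 (30 mol %), 2,2'-isopropylidenebis[(4R)-4-tert-butyl-2-oxazoline] (33 mol %), 5 (3 equiv), THF, −78 → −20 °C; then 1 M HCl, THF, 0 °C
Reagents that add atoms: none
Why: The ketone and ester oxygens of 20 chelate the square-planar divalent copper centre of the Cu(OTf)2–bis(oxazoline) complex, the enol silane 5 attacks the activated ketone carbon (new C4–C5 bond) and its silyl group passes to the copper-bound alkoxide to give 21 and release the catalyst. Aqueous acid then cleaves the O–Si bond and the tertiary hydroxyl of 22 closes ring A by 5-exo-trig acyl substitution at the pyruvate ester of the former nucleophile (new O1–C2 bond, loss of methanol), after which the 3-keto lactone enolises to the conjugated C3 enol. The closest known reactions are the copper bis(oxazoline)-catalysed Mukaiyama aldol addition of enol silanes to pyruvate esters and the aldol–lactonisation of arylpyruvates to 3-hydroxy-4-aryl butenolides. C5 should be set as R by the (4R,4'R) ligand, whose tert-butyl groups block the si face of the chelated ketone so that 5 adds to the re face, and the transient C4 centre is erased by enolisation. The step needs crossed rather than self-condensation and reaction at the keto ester alone: 5 has no ketone and cannot act as an electrophile, 20 arrives as the keto tautomer from the neutral oxidation of step 16 and should not enolise in the absence of base, and only its 1,2-dicarbonyl unit can form the five-membered chelate, so the ester, lactone, enol ether and silyl ethers of ring B and the linker stay spectators.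

Step 18
Reactants: 23 pentasilylated target with free ring A enol
Product: 24 asperbutenolide A
Conditions: HF·pyridine (excess), pyridine, THF, 0 °C → rt
Reagents that add atoms: none
Why: Fluoride-mediated global desilylation removes the four aryl and one secondary TBS ethers under buffered, weakly acidic conditions that should not open the lactones, ionise the tertiary enol ether or cyclise the prenyl phenol.

Compound list
1 | (±)-2-hydroxy-3-(4-hydroxyphenyl)propanoic acid (DL-4-hydroxyphenyllactic acid) | OC(Cc1ccc(O)cc1)C(=O)O | starting material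
2 | methyl (±)-2-hydroxy-3-(4-hydroxyphenyl)propanoate | COC(=O)C(O)Cc1ccc(O)cc1 | intermediate
3 | methyl (±)-3-[4-(TBS-oxy)phenyl]-2-hydroxypropanoate | COC(=O)C(O)Cc1ccc(O[Si](C)(C)C(C)(C)C)cc1 | intermediate
4 | methyl 3-[4-(TBS-oxy)phenyl]-2-oxopropanoate | COC(=O)C(=O)Cc1ccc(O[Si](C)(C)C(C)(C)C)cc1 | intermediate
5 | methyl (Z)-3-[4-(TBS-oxy)phenyl]-2-(TMS-oxy)acrylate | COC(=O)/C(O[Si](C)(C)C)=C/c1ccc(O[Si](C)(C)C(C)(C)C)cc1 | intermediate
6 | 3-iodo-L-tyrosine | N[C@@H](Cc1ccc(O)c(I)c1)C(=O)O | starting material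
7 | (S)-2-hydroxy-3-(4-hydroxy-3-iodophenyl)propanoic acid | O[C@@H](Cc1ccc(O)c(I)c1)C(=O)O | intermediate
8 | methyl (S)-2-hydroxy-3-(4-hydroxy-3-iodophenyl)propanoate | COC(=O)[C@@H](O)Cc1ccc(O)c(I)c1 | intermediate
9 | methyl (S)-3-[4-(TBS-oxy)-3-iodophenyl]-2-hydroxypropanoate | COC(=O)[C@@H](O)Cc1ccc(O[Si](C)(C)C(C)(C)C)c(I)c1 | intermediate
10 | methyl (S)-3-[4-(TBS-oxy)-3-prenylphenyl]-2-hydroxypropanoate | COC(=O)[C@@H](O)Cc1ccc(O[Si](C)(C)C(C)(C)C)c(CC=C(C)C)c1 | intermediate
11 | methyl 3-[4-(TBS-oxy)-3-prenylphenyl]-2-oxopropanoate | COC(=O)C(=O)Cc1ccc(O[Si](C)(C)C(C)(C)C)c(CC=C(C)C)c1 | intermediate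
12 | dimethyl (2R)-2-{[4-(TBS-oxy)-3-prenylphenyl]methyl}-4-oxo-3-[4-(TBS-oxy)phenyl]-2-(TMS-oxy)pentanedioate, C3 epimers (silyl aldol adduct, not isolated) | COC(=O)C(=O)C(c1ccc(O[Si](C)(C)C(C)(C)C)cc1)[C@@](Cc1ccc(O[Si](C)(C)C(C)(C)C)c(CC=C(C)C)c1)(O[Si](C)(C)C)C(=O)OC | intermediate
13 | dimethyl (2R)-2-hydroxy-2-{[4-(TBS-oxy)-3-prenylphenyl]methyl}-4-oxo-3-[4-(TBS-oxy)phenyl]pentanedioate, C3 epimers (hydroxy keto diester, not isolated) | COC(=O)C(=O)C(c1ccc(O[Si](C)(C)C(C)(C)C)cc1)[C@@](Cc1ccc(O[Si](C)(C)C(C)(C)C)c(CC=C(C)C)c1)(O)C(=O)OC | intermediate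
14 | methyl (2R)-4-hydroxy-5-oxo-2-{[4-(TBS-oxy)-3-prenylphenyl]methyl}-3-[4-(TBS-oxy)phenyl]-2,5-dihydrofuran-2-carboxylate (ring B butenolide with free C3 enol) | COC(=O)[C@]1(Cc2ccc(O[Si](C)(C)C(C)(C)C)c(CC=C(C)C)c2)OC(=O)C(O)=C1c1ccc(O[Si](C)(C)C(C)(C)C)cc1 | intermediate
15 | methyl (S)-3-[4-(TBS-oxy)-3-prenylphenyl]-2-(TES-oxy)propanoate | COC(=O)[C@@H](O[Si](CC)(CC)CC)Cc1ccc(O[Si](C)(C)C(C)(C)C)c(CC=C(C)C)c1 | intermediate
16 | methyl (S)-3-[4-(TBS-oxy)-3-{[(2S)-3,3-dimethyloxiran-2-yl]methyl}phenyl]-2-(TES-oxy)propanoate | COC(=O)[C@@H](O[Si](CC)(CC)CC)Cc1ccc(O[Si](C)(C)C(C)(C)C)c(C[C@@H]2OC2(C)C)c1 | intermediate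
17 | methyl (2S)-3-{4-(TBS-oxy)-3-[(2S)-2-hydroxy-3-methyl-3-(RB-oxy)butyl]phenyl}-2-(TES-oxy)propanoate | COC(=O)[C@@H](O[Si](CC)(CC)CC)Cc1ccc(O[Si](C)(C)C(C)(C)C)c(C[C@H](O)C(C)(C)OC2=C(c3ccc(O[Si](C)(C)C(C)(C)C)cc3)[C@](Cc3ccc(O[Si](C)(C)C(C)(C)C)c(CC=C(C)C)c3)(C(=O)OC)OC2=O)c1 | intermediate
18 | methyl (2S)-3-{4-(TBS-oxy)-3-[(2S)-2-(TBS-oxy)-3-methyl-3-(RB-oxy)butyl]phenyl}-2-(TES-oxy)propanoate | COC(=O)[C@@H](O[Si](CC)(CC)CC)Cc1ccc(O[Si](C)(C)C(C)(C)C)c(C[C@H](O[Si](C)(C)C(C)(C)C)C(C)(C)OC2=C(c3ccc(O[Si](C)(C)C(C)(C)C)cc3)[C@](Cc3ccc(O[Si](C)(C)C(C)(C)C)c(CC=C(C)C)c3)(C(=O)OC)OC2=O)c1 | intermediate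
19 | methyl (2S)-2-hydroxy-3-{4-(TBS-oxy)-3-[(2S)-2-(TBS-oxy)-3-methyl-3-(RB-oxy)butyl]phenyl}propanoate | COC(=O)[C@@H](O)Cc1ccc(O[Si](C)(C)C(C)(C)C)c(C[C@H](O[Si](C)(C)C(C)(C)C)C(C)(C)OC2=C(c3ccc(O[Si](C)(C)C(C)(C)C)cc3)[C@](Cc3ccc(O[Si](C)(C)C(C)(C)C)c(CC=C(C)C)c3)(C(=O)OC)OC2=O)c1 | intermediate
20 | methyl 2-oxo-3-{4-(TBS-oxy)-3-[(2S)-2-(TBS-oxy)-3-methyl-3-(RB-oxy)butyl]phenyl}propanoate (α-keto ester carrying linker and ring B) | COC(=O)C(=O)Cc1ccc(O[Si](C)(C)C(C)(C)C)c(C[C@H](O[Si](C)(C)C(C)(C)C)C(C)(C)OC2=C(c3ccc(O[Si](C)(C)C(C)(C)C)cc3)[C@](Cc3ccc(O[Si](C)(C)C(C)(C)C)c(CC=C(C)C)c3)(C(=O)OC)OC2=O)c1 | intermediate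
21 | dimethyl (2R)-2-({4-(TBS-oxy)-3-[(2S)-2-(TBS-oxy)-3-methyl-3-(RB-oxy)butyl]phenyl}methyl)-4-oxo-3-[4-(TBS-oxy)phenyl]-2-(TMS-oxy)pentanedioate, C3 epimers (silyl aldol adduct, not isolated) | COC(=O)C(=O)C(c1ccc(O[Si](C)(C)C(C)(C)C)cc1)[C@@](Cc1ccc(O[Si](C)(C)C(C)(C)C)c(C[C@H](O[Si](C)(C)C(C)(C)C)C(C)(C)OC2=C(c3ccc(O[Si](C)(C)C(C)(C)C)cc3)[C@](Cc3ccc(O[Si](C)(C)C(C)(C)C)c(CC=C(C)C)c3)(C(=O)OC)OC2=O)c1)(O[Si](C)(C)C)C(=O)OC | intermediate
22 | dimethyl (2R)-2-hydroxy-2-({4-(TBS-oxy)-3-[(2S)-2-(TBS-oxy)-3-methyl-3-(RB-oxy)butyl]phenyl}methyl)-4-oxo-3-[4-(TBS-oxy)phenyl]pentanedioate, C3 epimers (hydroxy keto diester, not isolated) | COC(=O)C(=O)C(c1ccc(O[Si](C)(C)C(C)(C)C)cc1)[C@@](Cc1ccc(O[Si](C)(C)C(C)(C)C)c(C[C@H](O[Si](C)(C)C(C)(C)C)C(C)(C)OC2=C(c3ccc(O[Si](C)(C)C(C)(C)C)cc3)[C@](Cc3ccc(O[Si](C)(C)C(C)(C)C)c(CC=C(C)C)c3)(C(=O)OC)OC2=O)c1)(O)C(=O)OC | intermediate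
23 | methyl (2R)-4-hydroxy-5-oxo-3-[4-(TBS-oxy)phenyl]-2-({4-(TBS-oxy)-3-[(2S)-2-(TBS-oxy)-3-methyl-3-(RB-oxy)butyl]phenyl}methyl)-2,5-dihydrofuran-2-carboxylate (pentasilylated target, ring A enol free) | COC(=O)[C@]1(Cc2ccc(O[Si](C)(C)C(C)(C)C)c(C[C@H](O[Si](C)(C)C(C)(C)C)C(C)(C)OC3=C(c4ccc(O[Si](C)(C)C(C)(C)C)cc4)[C@](Cc4ccc(O[Si](C)(C)C(C)(C)C)c(CC=C(C)C)c4)(C(=O)OC)OC3=O)c2)OC(=O)C(O)=C1c1ccc(O[Si](C)(C)C(C)(C)C)cc1 | intermediate
24 | asperbutenolide A | COC(=O)[C@]1(Cc2ccc(O)c(C[C@H](O)C(C)(C)OC3=C(c4ccc(O)cc4)[C@](Cc4ccc(O)c(CC=C(C)C)c4)(C(=O)OC)OC3=O)c2)OC(=O)C(O)=C1c1ccc(O)cc1 | target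

Total step count: 18. Longest linear sequence: 12 steps (6 → 24, through steps 5–10 and 13–18, or equally through steps 5–8 and 11–18).

Steps most likely to fail

Step 17. Enolisation of 20 at its benzylic carbon on the Lewis acid, proton transfer to the enol silane, and slow addition of a trisubstituted push–pull enol silane to a hindered ketone could erode conversion, cross-selectivity or facial selectivity. The fallback gives up catalyst control in favour of the direct base-mediated crossed aldol–lactonisation of two arylpyruvates. Setting out from 20 and an excess of keto ester 4, DBU in THF at 0 °C followed by acidification should give 23 together with the ring A C5 epimer of 23 F1. The two are diastereomers because of the centres already present, and would be separated by preparative HPLC. The self-condensation product of 4 and the regioisomeric cross product would be removed at the same stage, and the route is rejoined at 23.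

Step 13. Hydride shift in the activated epoxide (Meinwald rearrangement to the isopropyl ketone), participation of the ortho silyloxy group or the arene, and attack at the secondary carbon could outrun capture by the hindered enol. The fallback forms the tertiary ether by O-alkylation with an α-bromo ketone and sets the carbinol by reduction. Setting out from 14, Cs2CO3 and 3-bromo-3-methylbutan-2-one in MeCN should give the ring B C3-O-(2-methyl-3-oxobutan-2-yl) ether F2. In parallel, iodide 9 is silylated (TESCl, imidazole) to the TES-protected iodo lactate F3. Ketone α-arylation of F2 with F3 (Pd2(dba)3, Xantphos, K3PO4, toluene, 80 °C) should give the benzyl ketone F4. Reduction with (R)-2-methyl-CBS-oxazaborolidine and catecholborane (toluene, −78 °C), with the tertiary alkoxyalkyl group acting as the large substituent, should deliver the S carbinol and rejoin the route at 17.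

Step 10. The same hazards as in step 17 apply to the first ring closure (enolisation of 11, slow addition, modest facial selectivity). The fallback makes ring B without a chiral catalyst and resolves it through the next bond formation. Setting out from 11 and an excess of 4, DBU in THF should give the racemic ring B butenolide F5. This is carried through the epoxide opening of step 13 with enantiopure 16, which converts the two enantiomers into 17 and the ring B C5 epimer of 17 F6. Chromatographic separation of these diastereomers rejoins the route at 17.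

Further compounds
F1 | step 17 | ring A C5 epimer of 23, methyl (2S)-4-hydroxy-5-oxo-3-[4-(TBS-oxy)phenyl]-2-({4-(TBS-oxy)-3-[(2S)-2-(TBS-oxy)-3-methyl-3-(RB-oxy)butyl]phenyl}methyl)-2,5-dihydrofuran-2-carboxylate | COC(=O)[C@@]1(Cc2ccc(O[Si](C)(C)C(C)(C)C)c(C[C@H](O[Si](C)(C)C(C)(C)C)C(C)(C)OC3=C(c4ccc(O[Si](C)(C)C(C)(C)C)cc4)[C@](Cc4ccc(O[Si](C)(C)C(C)(C)C)c(CC=C(C)C)c4)(C(=O)OC)OC3=O)c2)OC(=O)C(O)=C1c1ccc(O[Si](C)(C)C(C)(C)C)cc1
F2 | step 13 | methyl (2R)-4-[(2-methyl-3-oxobutan-2-yl)oxy]-5-oxo-2-{[4-(TBS-oxy)-3-prenylphenyl]methyl}-3-[4-(TBS-oxy)phenyl]-2,5-dihydrofuran-2-carboxylate | COC(=O)[C@]1(Cc2ccc(O[Si](C)(C)C(C)(C)C)c(CC=C(C)C)c2)OC(=O)C(OC(C)(C)C(C)=O)=C1c1ccc(O[Si](C)(C)C(C)(C)C)cc1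
F3 | step 13 | methyl (S)-3-[4-(TBS-oxy)-3-iodophenyl]-2-(TES-oxy)propanoate | COC(=O)[C@@H](O[Si](CC)(CC)CC)Cc1ccc(O[Si](C)(C)C(C)(C)C)c(I)c1
F4 | step 13 | methyl (2S)-3-{4-(TBS-oxy)-3-[3-methyl-2-oxo-3-(RB-oxy)butyl]phenyl}-2-(TES-oxy)propanoate | COC(=O)[C@@H](O[Si](CC)(CC)CC)Cc1ccc(O[Si](C)(C)C(C)(C)C)c(CC(=O)C(C)(C)OC2=C(c3ccc(O[Si](C)(C)C(C)(C)C)cc3)[C@](Cc3ccc(O[Si](C)(C)C(C)(C)C)c(CC=C(C)C)c3)(C(=O)OC)OC2=O)c1
F5 | step 10 | racemic methyl 4-hydroxy-5-oxo-2-{[4-(TBS-oxy)-3-prenylphenyl]methyl}-3-[4-(TBS-oxy)phenyl]-2,5-dihydrofuran-2-carboxylate | COC(=O)C1(Cc2ccc(O[Si](C)(C)C(C)(C)C)c(CC=C(C)C)c2)OC(=O)C(O)=C1c1ccc(O[Si](C)(C)C(C)(C)C)cc1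
F6 | step 10 | ring B C5 epimer of 17, with the (5S) ring B unit bound through its C3 oxygen | COC(=O)[C@@H](O[Si](CC)(CC)CC)Cc1ccc(O[Si](C)(C)C(C)(C)C)c(C[C@H](O)C(C)(C)OC2=C(c3ccc(O[Si](C)(C)C(C)(C)C)cc3)[C@@](Cc3ccc(O[Si](C)(C)C(C)(C)C)c(CC=C(C)C)c3)(C(=O)OC)OC2=O)c1
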